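The earlier runs and the new flask are simulated with constants of no real substance; the scatter is artificial.

**Early readings.** At early times the target readings carried a scatter of 0.5 percentage points: after 20.0 min Monday's run read 1.6% and after 20.0 min Saturday's read 1.7%. Both runs had the same charges of substrate, 0.25 M, and free catalyst, 0.12 mM, but partner stood at 0.237 M against 0.12 M, so I compared these two amounts, taken at one time.

| setting | Monday's | Saturday's | flask |
|---|---|---|---|
| substrate | 0.25 M | 0.25 M | 0.25 M |
| partner | 0.237 M | 0.12 M | 0.237 M |
| free catalyst | 0.12 mM | 0.12 mM | 0.12 mM |
| remark | the very flask that is asked about, followed so far | run made earlier |  |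

| run | time / min | target / % |
|---|---|---|
| Monday's | 1.50 | 1.2 |
| Monday's | 2.50 | 0 |
| Monday's | 4.00 | 0.4 |
| Monday's | 8.00 | 1.0 |
| Monday's | 12.0 | 1.3 |
| Monday's | 20.0 | 1.6 |
| Saturday's | 3.00 | 0.6 |
| Saturday's | 10.0 | 0.3 |
| Saturday's | 20.0 | 1.7 |
| Saturday's | 25.0 | 1.8 |
| Saturday's | 40.0 | 3.7 |
| Saturday's | 50.0 | 4.7 |

(scatter of a reading: 0.5 percentage points)

- what was read earlier has a scatter of 0.5 percentage points, one standard deviation
- what may be going on: 2 free catalyst <-> resting dimer; partner + catalyst intermediate -> free catalyst + target; free catalyst + open intermediate <-> catalyst intermediate; substrate + free catalyst <-> free catalyst + open intermediate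
- no earlier run changes the charge of free catalyst; that part of a forecast is a guess
- what has left substrate counts as converted, also if it is not yet product

* apparent order in partner when 20% of the substrate are converted (percent change of the rate of making target for one percent more partner charged)
* apparent order in free catalyst when 20% of the substrate are converted (percent change of the rate of making target for one percent more free catalyst charged)

**Pair blur.** I took an order from such a pair as the logarithm of the ratio of the amounts divided by the logarithm of the ratio of the partner charges, and this gave −0.0891. The pair blur is the relative scatter of the two readings, added in quadrature and divided by that same logarithm: 0.631. I committed to nothing sharper for partner. For free catalyst I had no pair.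

**The forecast.** It gave 0.2 in partner, holding that “the partner step is probably not rate-limiting”, and 0.7 in free catalyst. Its partner order differed from my reading by less than one blur.

**The flask.** The simulation gave 0.66 in partner and 0.66 in free catalyst.

    2 free catalyst ⇌ resting dimer, settled at all times (K = 12000 L mol⁻¹)
    partner + catalyst intermediate → free catalyst + target (k = 3.70 L mol⁻¹ s⁻¹)
    free catalyst + open intermediate ⇌ catalyst intermediate (K = 4.00 L mol⁻¹, k = 7.30 L mol⁻¹ s⁻¹)
    substrate + free catalyst ⇌ free catalyst + open intermediate (K = 0.640, k = 6.30 L mol⁻¹ s⁻¹)

The partner order of the flask was 1.05 blurs, a size this pair left unresolved. At 13.3 min catalyst intermediate in the flask had a half-life of 0.80 s by the partner step, while by its return to free catalyst and open intermediate it had a shorter half-life of 0.380 s. Twice the partner multiplied the rate by 1.49, an order averaged over that doubling of 0.572, which is 0.906 blurs.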